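**Retrosynthetic overview**
- Target ⇐ methyl ester ⇐ C6 quaternary centre made last, by a ligand-controlled Pd dearomative n-prenylation of a 6-alkyl-5,7-dihydroxychromanone (the proposed new step).
- The 6-CH2-cyclobutyl group ⇐ reductive alkylation of the free C6–H with a cis-cyclobutanecarbaldehyde taken from (−)-verbenone (the cyclobutane is chiral pool and is never built).
- Aromatic core ⇐ lactone methanolysis and O-demethylation ⇐ cis-2,3-dimethylchromanone closed by a quinine-catalysed oxa-Michael addition of a tigloyl phenol.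
- Benzylic centre ⇐ CuH asymmetric conjugate reduction of a 4-phenylcoumarin; the 7-OMe group and the lactone leave only one phenol free to close the chromanone.
- Ring order: coumarin lactone (bought) → dihydrocoumarin → chromanone ring → lactone opened → carbocycle dearomatised.

Assumption: the catalyst antipodes named ((S)-DTBM-SEGPHOS, (−)-quinine) are those expected by analogy to give the drawn configurations; if a sense proves opposite, the mirror-image catalyst (quinidine for quinine) is used in the same step. The Trost ligand enantiomer that gives 21 is chosen by trial. Ring positions of the chromanone compounds are given in chromanone numbering (O1, C2, C3, C4=O, C4a, C5–C8, C8a).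

**Route**

Step 1
Reactants: 1 5,7-dihydroxy-4-phenylcoumarin
Product: 2 5-hydroxy-7-methoxy-4-phenylcoumarin
Conditions: MeI (1.05 equiv), K2CO3 (1.1 equiv), acetone, rt
Reagents that add atoms: iodomethane, CI
Why: Williamson O-methylation goes to the unhindered 7-OH, because the 5-OH is shielded by the twisted peri 4-phenyl ring.

Step 2
Reactants: 2 5-hydroxy-7-methoxy-4-phenylcoumarin
Product: 3 (4S)-5-hydroxy-7-methoxy-4-phenylchroman-2-one
Conditions: Cu(OAc)2·H2O (5 mol%), (S)-DTBM-SEGPHOS (5.5 mol%), (EtO)2MeSiH, t-BuOH, toluene, 0 °C to rt; aq NH4F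
Reagents that add atoms: none
Why: CuH-catalysed asymmetric conjugate reduction of the β-aryl unsaturated lactone delivers hydride to one face of C4 under ligand control and so sets the benzylic centre as S.

Step 3
Reactants: 3 (4S)-5-hydroxy-7-methoxy-4-phenylchroman-2-one; 4 tigloyl chloride ((2E)-2-methylbut-2-enoyl chloride)
Product: 5 (4S)-5-hydroxy-7-methoxy-6-[(2E)-2-methylbut-2-enoyl]-4-phenylchroman-2-one
Conditions: TiCl4 (2.5 equiv), CH2Cl2, −20 to 0 °C, cold aqueous quench
Reagents that add atoms: none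
Why: Titanium-phenolate-directed ortho Friedel–Crafts acylation puts the E-enoyl group on C6, the only free position ortho to the phenol; any C8-acyl isomer translactonises under the amine of step 4 into the same ketone-chelated phenol.

Step 4
Reactants: 5 (4S)-5-hydroxy-7-methoxy-6-[(2E)-2-methylbut-2-enoyl]-4-phenylchroman-2-one
Product: 6 (2R,3S,10S)-5-methoxy-2,3-dimethyl-10-phenyl-2,3,9,10-tetrahydro-4H,8H-pyrano[2,3-f]chromene-4,8-dione
Conditions: (−)-quinine (20 mol%), chlorobenzene, 15 °C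
Reagents that add atoms: none
Why: Cinchona-catalysed intramolecular oxa-Michael addition, in which the only free phenol adds to one face of the enone β-carbon (C2 = R) and kinetic protonation of the enol gives the cis (3S) chromanone.

Step 5
Reactants: 6 (2R,3S,10S)-5-methoxy-2,3-dimethyl-10-phenyl-2,3,9,10-tetrahydro-4H,8H-pyrano[2,3-f]chromene-4,8-dione
Product: 8 (2R,3S,10S)-5-hydroxy-2,3-dimethyl-10-phenyl-2,3,9,10-tetrahydro-4H,8H-pyrano[2,3-f]chromene-4,8-dione, via aryl dichloroborinate 7 (not isolated)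
Conditions: BCl3 (1.5 equiv), CH2Cl2, −78 to −20 °C; H2O
Reagents that add atoms: boron trichloride, ClB(Cl)Cl (its BCl2 group is carried by 7 only)
Why: Chelation-controlled cleavage of the methyl ether peri to the chromanone carbonyl; no base is present, so the epimerisable C3 centre is kept.

Step 6
Reactants: 8 (2R,3S,10S)-5-hydroxy-2,3-dimethyl-10-phenyl-2,3,9,10-tetrahydro-4H,8H-pyrano[2,3-f]chromene-4,8-dione
Product: 9 methyl (3S)-3-[(2R,3S)-5,7-dihydroxy-2,3-dimethyl-4-oxo-3,4-dihydro-2H-chromen-8-yl]-3-phenylpropanoate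
Conditions: NaOMe (2.2 equiv), MeOH, 0 °C; AcOH quench at 0 °C
Reagents that add atoms: sodium methoxide, [Na+].[O-]C
Why: Methanolysis of the aryl lactone frees the 7-OH; the 5-phenoxide formed first turns the ketone into a vinylogous carboxylate, which suppresses enolisation and retro-oxa-Michael at C2/C3.

Step 7
Reactants: 10 (1S,5S)-(−)-verbenone
Product: 12 (1S,3R)-3-acetyl-2,2-dimethylcyclobutane-1-carboxylic acid (cis-pinononic acid), via alpha-keto acid 11 (not isolated)
Conditions: RuCl3·xH2O (2 mol%), NaIO4 (4.2 equiv), EtOAc/MeCN/H2O, rt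
Reagents that add atoms: sodium periodate, [Na+].[O-]I(=O)(=O)=O; water, O
Why: RuO4 oxidative cleavage of the enone C=C followed by oxidative decarboxylation of the α-keto acid; both ring stereocentres come unchanged from the chiral pool.

Step 8
Reactants: 12 (1S,3R)-3-acetyl-2,2-dimethylcyclobutane-1-carboxylic acid
Product: 14 (1S,3R)-3-acetyl-N-methoxy-N,2,2-trimethylcyclobutane-1-carboxamide, via acyl imidazolide 13 (not isolated)
Conditions: CDI, CH2Cl2, rt; then MeNH(OMe)·HCl, rt
Reagents that add atoms: 1,1'-carbonyldiimidazole, O=C(n1ccnc1)n1ccnc1 (imidazolyl of 13 only); N,O-dimethylhydroxylamine hydrochloride, CNOC.Cl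
Why: Weinreb amide formation through the acyl imidazolide under near-neutral conditions that leave both α-stereocentres alone.

Step 9
Reactants: 14 (1S,3R)-3-acetyl-N-methoxy-N,2,2-trimethylcyclobutane-1-carboxamide
Product: 15 (1S,3S)-N-methoxy-N,2,2-trimethyl-3-(prop-1-en-2-yl)cyclobutane-1-carboxamide
Conditions: Ph3PCH3Br (1.5 equiv), KOtBu (1.4 equiv), THF, 0 °C to rt
Reagents that add atoms: methyltriphenylphosphonium bromide, C[P+](c1ccccc1)(c1ccccc1)c1ccccc1.[Br-]
Why: Wittig methylenation of the methyl ketone, with base kept below the phosphonium salt so that no free alkoxide epimerises C3 (the descriptor changes from R to S by CIP priority only).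

Step 10
Reactants: 15 (1S,3S)-N-methoxy-N,2,2-trimethyl-3-(prop-1-en-2-yl)cyclobutane-1-carboxamide
Product: 16 (1S,3S)-2,2-dimethyl-3-(prop-1-en-2-yl)cyclobutane-1-carbaldehyde
Conditions: LiAlH4, THF, −20 to 0 °C; Rochelle salt; used at once
Reagents that add atoms: none
Why: Weinreb amide reduction stops at the chelated tetrahedral intermediate and gives the aldehyde on work-up with no over-reduction.

Step 11
Reactants: 9 methyl (3S)-3-[(2R,3S)-5,7-dihydroxy-2,3-dimethyl-4-oxo-3,4-dihydro-2H-chromen-8-yl]-3-phenylpropanoate; 16 (1S,3S)-2,2-dimethyl-3-(prop-1-en-2-yl)cyclobutane-1-carbaldehyde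
Product: 18 methyl (3S)-3-[(2R,3S)-6-{[(1R,3S)-2,2-dimethyl-3-(prop-1-en-2-yl)cyclobutyl]methyl}-5,7-dihydroxy-2,3-dimethyl-4-oxo-3,4-dihydro-2H-chromen-8-yl]-3-phenylpropanoate, via o-quinone methide 17 (not isolated)
Conditions: L-proline (20 mol%), Hantzsch ester (1.3 equiv), CH2Cl2, rt
Reagents that add atoms: none
Why: Three-component reductive alkylation (amine-catalysed Knoevenagel condensation at C6, the only free ring carbon, then Hantzsch-ester hydride transfer to the o-quinone methide); the hindered α-branched aldehyde forms an enamine only slowly, so the cyclobutane centre next to it is kept and no new stereocentre arises.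

Step 12
Reactants: 19 3-methylbut-2-en-1-ol (prenol)
Product: 20 methyl 3-methylbut-2-en-1-yl carbonate
Conditions: ClCO2Me, pyridine, CH2Cl2, 0 °C
Reagents that add atoms: methyl chloroformate, COC(Cl)=O
Why: Simple O-acylation of the allylic alcohol gives the ionisable carbonate for Pd chemistry.

Step 13
Reactants: 18 methyl (3S)-3-[(2R,3S)-6-{[(1R,3S)-2,2-dimethyl-3-(prop-1-en-2-yl)cyclobutyl]methyl}-5,7-dihydroxy-2,3-dimethyl-4-oxo-3,4-dihydro-2H-chromen-8-yl]-3-phenylpropanoate; 20 methyl 3-methylbut-2-en-1-yl carbonate (1.3 equiv)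
Product: 21 methyl (3S)-3-[(2R,3S,6R)-6-{[(1R,3S)-2,2-dimethyl-3-(prop-1-en-2-yl)cyclobutyl]methyl}-4-hydroxy-2,3-dimethyl-6-(3-methylbut-2-en-1-yl)-5,7-dioxo-3,5,6,7-tetrahydro-2H-chromen-8-yl]-3-phenylpropanoate
Conditions: Pd2(dba)3·CHCl3 (2.5 mol%), DACH-phenyl Trost ligand (7.5 mol%, the enantiomer that delivers the (6R) product), toluene, 0 °C to rt
Reagents that add atoms: none
Why: Proposed new method: a ligand-controlled, face-selective Pd dearomative n-prenylation of an unprotected 6-alkyl acylphloroglucinol, in which ionisation of 20 gives (η3-prenyl)Pd(L*)+ and methoxide, the methoxide deprotonates the acidic 7-OH, and the planar phloroglucinolate attacks outer-sphere through C6 (flanked by two oxygen donors and bearing only a primary alkyl group, whereas C8 is blocked by the sec-benzylic group) at the unsubstituted allyl terminus, while O-prenyl ethers are re-ionised by Pd(0) so the irreversible C–C bond formation drains the mixture; the ligand amide N–H groups bind the C7–O−/C5–OH···O=C4 edge of the ion-paired nucleophile and the ligand walls leave one π-face of C6 open, so the catalyst and not the remote centres sets C6 as R; the closest known reactions are Pd/Trost-ligand asymmetric allylic prenylation of prochiral enolates to nucleophile-centred quaternary carbons and the non-stereoselective Pd-catalysed dearomative allylation of acylphloroglucinols.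

Step 14
Reactants: 21 methyl (3S)-3-[(2R,3S,6R)-6-{[(1R,3S)-2,2-dimethyl-3-(prop-1-en-2-yl)cyclobutyl]methyl}-4-hydroxy-2,3-dimethyl-6-(3-methylbut-2-en-1-yl)-5,7-dioxo-3,5,6,7-tetrahydro-2H-chromen-8-yl]-3-phenylpropanoate
Product: 22 (3S)-3-[(2R,3S,6R)-6-{[(1R,3S)-2,2-dimethyl-3-(prop-1-en-2-yl)cyclobutyl]methyl}-4-hydroxy-2,3-dimethyl-6-(3-methylbut-2-en-1-yl)-5,7-dioxo-3,5,6,7-tetrahydro-2H-chromen-8-yl]-3-phenylpropanoic acid (CNP0328119.1)
Conditions: LiOH·H2O (4 equiv), THF/H2O, 0 °C to rt; 1 M HCl to pH 3 at 0 °C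
Reagents that add atoms: lithium hydroxide monohydrate, [Li+].[OH-].O
Why: Saponification of the methyl ester; the enolised triketone is present as its delocalised enolate, which protects the C5/C7 carbonyls from retro-Claisen attack and C3 from epimerisation.

**Compound list**
1 | 5,7-dihydroxy-4-phenylcoumarin | O=c1cc(-c2ccccc2)c2c(O)cc(O)cc2o1 | starting material
2 | 5-hydroxy-7-methoxy-4-phenylcoumarin | O=c1cc(-c2ccccc2)c2c(O)cc(OC)cc2o1 | intermediate
3 | (4S)-5-hydroxy-7-methoxy-4-phenylchroman-2-one | O=C1C[C@@H](c2ccccc2)c2c(O)cc(OC)cc2O1 | intermediate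
4 | tigloyl chloride, (2E)-2-methylbut-2-enoyl chloride | C/C=C(\C)C(Cl)=O | starting material
5 | (4S)-5-hydroxy-7-methoxy-6-[(2E)-2-methylbut-2-enoyl]-4-phenylchroman-2-one | COc1cc2OC(=O)C[C@@H](c3ccccc3)c2c(O)c1C(=O)/C(C)=C/C | intermediate
6 | (2R,3S,10S)-5-methoxy-2,3-dimethyl-10-phenyl-2,3,9,10-tetrahydro-4H,8H-pyrano[2,3-f]chromene-4,8-dione (cis-2,3-dimethylchromanone fused to the 4-phenyl-dihydrocoumarin lactone) | C[C@H]1Oc2c3c(cc(OC)c2C(=O)[C@H]1C)OC(=O)C[C@H]3c1ccccc1 | intermediate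
7 | 5-O-dichloroboryl derivative of 8 (aryl dichloroborinate, in situ) | C[C@H]1Oc2c3c(cc(OB(Cl)Cl)c2C(=O)[C@H]1C)OC(=O)C[C@H]3c1ccccc1 | intermediate
8 | (2R,3S,10S)-5-hydroxy-2,3-dimethyl-10-phenyl-2,3,9,10-tetrahydro-4H,8H-pyrano[2,3-f]chromene-4,8-dione | C[C@H]1Oc2c3c(cc(O)c2C(=O)[C@H]1C)OC(=O)C[C@H]3c1ccccc1 | intermediate
9 | methyl (3S)-3-[(2R,3S)-5,7-dihydroxy-2,3-dimethyl-4-oxo-3,4-dihydro-2H-chromen-8-yl]-3-phenylpropanoate | C[C@H]1Oc2c([C@@H](CC(=O)OC)c3ccccc3)c(O)cc(O)c2C(=O)[C@H]1C | intermediate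
10 | (1S,5S)-(−)-verbenone | CC1=CC(=O)[C@H]2C[C@@H]1C2(C)C | starting material
11 | 2-[(1S,3R)-3-acetyl-2,2-dimethylcyclobutyl]-2-oxoacetic acid (in situ) | CC(=O)[C@@H]1C[C@H](C(=O)C(=O)O)C1(C)C | intermediate
12 | (1S,3R)-3-acetyl-2,2-dimethylcyclobutane-1-carboxylic acid | CC(=O)[C@@H]1C[C@H](C(=O)O)C1(C)C | intermediate
13 | 1-[(1R,3S)-3-(imidazole-1-carbonyl)-2,2-dimethylcyclobutyl]ethan-1-one (acyl imidazolide of 12, in situ) | CC(=O)[C@@H]1C[C@H](C(=O)n2ccnc2)C1(C)C | intermediate
14 | (1S,3R)-3-acetyl-N-methoxy-N,2,2-trimethylcyclobutane-1-carboxamide | CC(=O)[C@@H]1C[C@H](C(=O)N(C)OC)C1(C)C | intermediate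
15 | (1S,3S)-N-methoxy-N,2,2-trimethyl-3-(prop-1-en-2-yl)cyclobutane-1-carboxamide | C=C(C)[C@@H]1C[C@H](C(=O)N(C)OC)C1(C)C | intermediate
16 | (1S,3S)-2,2-dimethyl-3-(prop-1-en-2-yl)cyclobutane-1-carbaldehyde | C=C(C)[C@@H]1C[C@H](C=O)C1(C)C | intermediate
17 | o-quinone methide: methyl (3S)-3-[(2R,3S)-6-{[(1R,3S)-2,2-dimethyl-3-(prop-1-en-2-yl)cyclobutyl]methylidene}-5-hydroxy-2,3-dimethyl-4,7-dioxo-3,4,6,7-tetrahydro-2H-chromen-8-yl]-3-phenylpropanoate (in situ, C=C geometry not defined) | C[C@H]1OC2=C([C@@H](CC(=O)OC)c3ccccc3)C(=O)C(=C[C@H]3C[C@@H](C(C)=C)C3(C)C)C(O)=C2C(=O)[C@H]1C | intermediate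
18 | methyl (3S)-3-[(2R,3S)-6-{[(1R,3S)-2,2-dimethyl-3-(prop-1-en-2-yl)cyclobutyl]methyl}-5,7-dihydroxy-2,3-dimethyl-4-oxo-3,4-dihydro-2H-chromen-8-yl]-3-phenylpropanoate | C[C@H]1Oc2c([C@@H](CC(=O)OC)c3ccccc3)c(O)c(C[C@H]3C[C@@H](C(C)=C)C3(C)C)c(O)c2C(=O)[C@H]1C | intermediate
19 | 3-methylbut-2-en-1-ol (prenol) | CC(C)=CCO | starting material
20 | methyl 3-methylbut-2-en-1-yl carbonate | COC(=O)OCC=C(C)C | intermediate
21 | methyl (3S)-3-[(2R,3S,6R)-6-{[(1R,3S)-2,2-dimethyl-3-(prop-1-en-2-yl)cyclobutyl]methyl}-4-hydroxy-2,3-dimethyl-6-(3-methylbut-2-en-1-yl)-5,7-dioxo-3,5,6,7-tetrahydro-2H-chromen-8-yl]-3-phenylpropanoate | C=C(C)[C@@H]1C[C@H](C[C@@]2(CC=C(C)C)C(=O)C3=C(O)[C@@H](C)[C@@H](C)OC3=C([C@@H](CC(=O)OC)c3ccccc3)C2=O)C1(C)C | intermediate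
22 | (3S)-3-[(2R,3S,6R)-6-{[(1R,3S)-2,2-dimethyl-3-(prop-1-en-2-yl)cyclobutyl]methyl}-4-hydroxy-2,3-dimethyl-6-(3-methylbut-2-en-1-yl)-5,7-dioxo-3,5,6,7-tetrahydro-2H-chromen-8-yl]-3-phenylpropanoic acid | C=C(C)[C@@H]1C[C@H](C[C@@]2(CC=C(C)C)C(=O)C3=C(O)[C@@H](C)[C@@H](C)OC3=C([C@@H](CC(=O)O)c3ccccc3)C2=O)C1(C)C | target

**Summary**
Total step count: 14. Longest linear sequence: 9 steps (1 → 22 through steps 1–6, 11, 13 and 14); the cyclobutane branch (steps 7–10) and step 12 converge on it.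

**Three steps most likely to fail**

Step 13 (the proposed new step). The ligand may not override the substrate, giving low diastereoselectivity at C6, or O-prenylation and branched attack may compete. The fallback sets out from 18 and comes back at 21 and uses the classical base-mediated alkylative dearomatisation of acylphloroglucinols: 18 with NaOMe (2 equiv) and prenyl bromide in MeOH at 0 °C gives 21 together with its C6 epimer, methyl (3S)-3-[(2R,3S,6S)-6-{[(1R,3S)-2,2-dimethyl-3-(prop-1-en-2-yl)cyclobutyl]methyl}-4-hydroxy-2,3-dimethyl-6-(3-methylbut-2-en-1-yl)-5,7-dioxo-3,5,6,7-tetrahydro-2H-chromen-8-yl]-3-phenylpropanoate F1, as a roughly 1:1 pair. Because the other five stereocentres are fixed, the two are diastereomers and are separated by preparative HPLC; 21 then goes on to step 14.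

Step 11. The hindered aldehyde may condense slowly, the o-quinone methide may be trapped by a second arene or by its own isopropenyl group, and the aldehyde α-centre may epimerise. The fallback sets out from 9 and 16 and comes back at 18 by a Negishi sp2–sp3 coupling that involves no enolisable aldehyde at the C–C bond-forming stage. Compound 9 is iodinated at its only free ring position (NIS, MeCN, 0 °C) to methyl (3S)-3-[(2R,3S)-5,7-dihydroxy-6-iodo-2,3-dimethyl-4-oxo-3,4-dihydro-2H-chromen-8-yl]-3-phenylpropanoate F2. Compound 16 is reduced (NaBH4, MeOH, 0 °C) to [(1S,3S)-2,2-dimethyl-3-(prop-1-en-2-yl)cyclobutyl]methanol F3 and converted (I2, PPh3, imidazole, CH2Cl2) into (1S,3S)-1-(iodomethyl)-2,2-dimethyl-3-(prop-1-en-2-yl)cyclobutane F4. Polar iodine–lithium exchange (t-BuLi, Et2O/pentane, −78 °C, which avoids the ring-opening cyclobutylcarbinyl radical) gives {[(1S,3S)-2,2-dimethyl-3-(prop-1-en-2-yl)cyclobutyl]methyl}lithium F5, and ZnCl2 turns it into {[(1S,3S)-2,2-dimethyl-3-(prop-1-en-2-yl)cyclobutyl]methyl}zinc chloride F6. Coupling of F2 with excess F6 (Pd(OAc)2, SPhos, THF, rt; two equivalents are spent on the phenols) gives 18.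

Step 4. On this new substrate the cis/trans ratio or the enantio-sense of the alkaloid-catalysed cyclisation may be poor, and the cis product is base-labile until step 5. The fallback sets out from 3 (so it also replaces step 3) and comes back at 6 by the aldol/Mitsunobu construction of cis-chromanones. Compound 3 is acylated with propanoyl chloride (TiCl4, CH2Cl2, 0 °C) to (4S)-5-hydroxy-7-methoxy-4-phenyl-6-propanoylchroman-2-one F7. Its E-boron enolate ((c-Hex)2BCl, Et3N, Et2O, −78 °C) adds to acetaldehyde to give the two anti aldols, (4S)-5-hydroxy-6-[(2S,3S)-3-hydroxy-2-methylbutanoyl]-7-methoxy-4-phenylchroman-2-one F8 and (4S)-5-hydroxy-6-[(2R,3R)-3-hydroxy-2-methylbutanoyl]-7-methoxy-4-phenylchroman-2-one F9, which are diastereomers because of the fixed 4S centre and are separated on silica. Mitsunobu closure of F8 (PPh3, DIAD, THF, 0 °C) by the chelated phenol, with inversion at the carbinol carbon, turns the anti aldol into the cis-2,3-dimethylchromanone 6.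

**Further compounds**
F1 | step 13 | methyl (3S)-3-[(2R,3S,6S)-6-{[(1R,3S)-2,2-dimethyl-3-(prop-1-en-2-yl)cyclobutyl]methyl}-4-hydroxy-2,3-dimethyl-6-(3-methylbut-2-en-1-yl)-5,7-dioxo-3,5,6,7-tetrahydro-2H-chromen-8-yl]-3-phenylpropanoate | C=C(C)[C@@H]1C[C@H](C[C@]2(CC=C(C)C)C(=O)C3=C(O)[C@@H](C)[C@@H](C)OC3=C([C@@H](CC(=O)OC)c3ccccc3)C2=O)C1(C)C
F2 | step 11 | methyl (3S)-3-[(2R,3S)-5,7-dihydroxy-6-iodo-2,3-dimethyl-4-oxo-3,4-dihydro-2H-chromen-8-yl]-3-phenylpropanoate | C[C@H]1Oc2c([C@@H](CC(=O)OC)c3ccccc3)c(O)c(I)c(O)c2C(=O)[C@H]1C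
F3 | step 11 | [(1S,3S)-2,2-dimethyl-3-(prop-1-en-2-yl)cyclobutyl]methanol | C=C(C)[C@@H]1C[C@H](CO)C1(C)C
F4 | step 11 | (1S,3S)-1-(iodomethyl)-2,2-dimethyl-3-(prop-1-en-2-yl)cyclobutane | C=C(C)[C@@H]1C[C@H](CI)C1(C)C
F5 | step 11 | {[(1S,3S)-2,2-dimethyl-3-(prop-1-en-2-yl)cyclobutyl]methyl}lithium | [Li]C[C@H]1C[C@@H](C(C)=C)C1(C)C
F6 | step 11 | {[(1S,3S)-2,2-dimethyl-3-(prop-1-en-2-yl)cyclobutyl]methyl}zinc chloride | Cl[Zn]C[C@H]1C[C@@H](C(C)=C)C1(C)C
F7 | step 4 | (4S)-5-hydroxy-7-methoxy-4-phenyl-6-propanoylchroman-2-one | COc1cc2OC(=O)C[C@@H](c3ccccc3)c2c(O)c1C(=O)CC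
F8 | step 4 | (4S)-5-hydroxy-6-[(2S,3S)-3-hydroxy-2-methylbutanoyl]-7-methoxy-4-phenylchroman-2-one | COc1cc2OC(=O)C[C@@H](c3ccccc3)c2c(O)c1C(=O)[C@@H](C)[C@H](C)O
F9 | step 4 | (4S)-5-hydroxy-6-[(2R,3R)-3-hydroxy-2-methylbutanoyl]-7-methoxy-4-phenylchroman-2-one | COc1cc2OC(=O)C[C@@H](c3ccccc3)c2c(O)c1C(=O)[C@H](C)[C@@H](C)O
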